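The ring atoms are labelled C1 (stereocentre), C2, C3=C4(Me) (Z), C5, C6, C7=C8(CO2H) (E), C9, C10, C11=C12(Me) (E), C13, C14. C1 carries the side chain C15(=C16H2)CH2CH2CH=CMe2.
The enabling feature is the array C14–C1–C15=C16H2. With a helper carboxyl on C14 it is the γ,δ-unsaturated acid retron of an ester-enolate [3,3] shift, so C1–C14 is cut back to an 18-membered allylic lactone (C14H2–C(=O)–O–C16H2–C15=C1), a ring that is not in the target.
The further cuts are the lactone C–O bond, C7=C8 (Wittig), C8–C9 (ylide alkylation), C13–C14 (Johnson–Claisen), the C15–side-chain bond (carbomagnesiation) and the C2–alkyne bond (copper acetylide plus allyl bromide).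
In the forward direction the eastern piece C1–C7/C15/C16 comes from neryl acetate (steps 1–7) and the western ylide C8–C14 is made in steps 8–12. Wittig union, macrolactonisation to the temporary 18-ring, contraction to the 14-ring, radical excision of the helper carboxyl and ester hydrolysis follow.
Stereochemistry: 3Z comes from nerol, 11E from a chair Johnson–Claisen, 7E from the stabilised ylide and E C1=C15 from anti-carbomagnesiation. C1 is set by a C2-symmetric chiral diazaborolidine on the boron enolate, relayed through a chair transition state, and the co-formed C14 centre is erased later.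

Key step: step 16

Assumption: the (S,S)-diazaborolidine is taken to leave open the enolate face that leads to (1S,14S)-31. The sense of induction on this lactone would be checked in the first run, and the equally accessible mirror-image reagent would be used if it proves opposite.
Remark: the labels C1–C16 are those of the plan, not the locants of the systematic names. Compounds 2 and 17 are racemates whose stereocentres are destroyed in steps 2 and 9.

Step 1
Reactants: 1 neryl acetate [(2Z)-3,7-dimethylocta-2,6-dien-1-yl acetate]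
Product: 2 (2Z)-5-(3,3-dimethyloxiran-2-yl)-3-methylpent-2-en-1-yl acetate (racemic)
Conditions: mCPBA (1.0 equiv), CH2Cl2, 0 °C
Reagents that add atoms: mCPBA O=C(OO)c1cccc(Cl)c1
Why: Prilezhaev epoxidation, in which the remote trisubstituted alkene is more electron-rich than the future C3=C4 alkene (deactivated by the allylic acetoxy group), so one equivalent of peracid should react there; the new stereocentre is racemic and is lost in step 2.

Step 2
Reactants: 2 (2Z)-5-(3,3-dimethyloxiran-2-yl)-3-methylpent-2-en-1-yl acetate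
Product: 3 (2Z)-3-methyl-6-oxohex-2-en-1-yl acetate
Conditions: H5IO6 (1.1 equiv), THF/H2O, 0 °C
Reagents that add atoms: none
Why: Acid-promoted opening of the epoxide to the glycol and Malaprade cleavage in the same pot should release the C7 aldehyde and acetone without touching the Z alkene or the acetate.

Step 3
Reactants: 3 (2Z)-3-methyl-6-oxohex-2-en-1-yl acetate
Product: 5 (2Z)-6,6-dimethoxy-3-methylhex-2-en-1-ol, via dimethyl acetal acetate 4 (not isolated)
Conditions: HC(OMe)3, p-TsOH (cat.), MeOH, rt; then K2CO3 (0.3 equiv), rt, one pot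
Reagents that add atoms: trimethyl orthoformate COC(OC)OC
Why: Acid-catalysed acetalisation masks the C7 aldehyde against the Grignard reagent of step 6, and carbonate-catalysed transesterification in the same methanol solution frees the allylic alcohol.

Step 4
Reactants: 5 (2Z)-6,6-dimethoxy-3-methylhex-2-en-1-ol
Product: 7 (2Z)-1-bromo-6,6-dimethoxy-3-methylhex-2-ene, via allylic mesylate 6 (not isolated)
Conditions: MsCl, Et3N, CH2Cl2, −40 °C; then LiBr, THF, 0 °C
Reagents that add atoms: lithium bromide [Li+].[Br-]; methanesulfonyl chloride CS(=O)(=O)Cl (its atoms stay only in 6)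
Why: Mesylation followed by SN2 displacement with bromide at low temperature is the standard non-acidic way to a neryl-type bromide and should keep both the Z geometry and the acetal.

Step 5
Reactants: 7 (2Z)-1-bromo-6,6-dimethoxy-3-methylhex-2-ene; 8 propargyl alcohol
Product: 9 (5Z)-9,9-dimethoxy-6-methylnon-5-en-2-yn-1-ol
Conditions: CuI (0.2 equiv), K2CO3, nBu4NBr (cat.), DMF, rt
Reagents that add atoms: none
Why: Allylation of a copper acetylide (SN2 at the primary end of the γ,γ-disubstituted allyl bromide) forms the C2–alkyne bond under conditions mild enough for the Z alkene, the acetal and the free hydroxyl group.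

Step 6
Reactants: 9 (5Z)-9,9-dimethoxy-6-methylnon-5-en-2-yn-1-ol; 10 5-bromo-2-methylpent-2-ene
Product: 13 (2E,5Z)-9,9-dimethoxy-6-methyl-2-(4-methylpent-3-en-1-yl)nona-2,5-dien-1-ol, via homoprenylmagnesium bromide 11 (not isolated), via oxamagnesacycle 12 (not isolated)
Conditions: 10, Mg, Et2O; then 9, CuI (0.2 equiv), Et2O, 0 °C to reflux; sat. aq. NH4Cl
Reagents that add atoms: magnesium [Mg] (its atoms stay only in 11 and 12)
Why: Alkoxide-directed, CuI-catalysed anti-carbomagnesiation of a 2-alkyn-1-ol delivers the alkyl group to the proximal alkyne carbon C15 and holds magnesium on C1 in the five-membered chelate 12, so that protonation leaves H cis and the C2 chain trans to CH2OH (E C1=C15).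

Step 7
Reactants: 13 (2E,5Z)-9,9-dimethoxy-6-methyl-2-(4-methylpent-3-en-1-yl)nona-2,5-dien-1-ol
Product: 14 (4Z,7E)-9-hydroxy-4-methyl-8-(4-methylpent-3-en-1-yl)nona-4,7-dienal
Conditions: PPTS (cat.), acetone/H2O, 40 °C
Reagents that add atoms: water O
Why: Mild acid-catalysed acetal hydrolysis, since a pyridinium salt should not ionise the primary allylic alcohol or isomerise the skipped diene.

Step 8
Reactants: 15 3-[(tert-butyldimethylsilyl)oxy]propanal; 16 isopropenylmagnesium bromide
Product: 17 5-[(tert-butyldimethylsilyl)oxy]-2-methylpent-1-en-3-ol (racemic)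
Conditions: THF, −78 to 0 °C; sat. aq. NH4Cl
Reagents that add atoms: none
Why: 1,2-Addition of an alkenyl Grignard reagent to an aldehyde gives a racemic carbinol centre that is consumed in step 9.

Step 9
Reactants: 17 5-[(tert-butyldimethylsilyl)oxy]-2-methylpent-1-en-3-ol; 18 trimethyl orthoacetate
Product: 20 methyl (4E)-7-[(tert-butyldimethylsilyl)oxy]-4-methylhept-4-enoate, via mixed ketene acetal 19 (not isolated)
Conditions: EtCO2H (cat.), excess 18, 110 °C, MeOH distilled off
Reagents that add atoms: none
Why: Johnson–Claisen (orthoester) rearrangement through a chair transition state with the CH2CH2OTBS group equatorial should give the E C11=C12 alkene, and it adds C14 and the carbonyl carbon of the later tether.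

Step 10
Reactants: 20 methyl (4E)-7-[(tert-butyldimethylsilyl)oxy]-4-methylhept-4-enoate
Product: 21 methyl (4E)-7-hydroxy-4-methylhept-4-enoate
Conditions: camphorsulfonic acid (cat.), MeOH, 0 °C to rt
Reagents that add atoms: none
Why: Acid-catalysed methanolysis of a primary silyl ether, with methanol as solvent making ester exchange degenerate.

Step 11
Reactants: 21 methyl (4E)-7-hydroxy-4-methylhept-4-enoate
Product: 22 methyl (4E)-7-iodo-4-methylhept-4-enoate
Conditions: I2, PPh3, imidazole, CH2Cl2, 0 °C
Reagents that add atoms: iodine II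
Why: Appel-type (Garegg–Samuelsson) iodination of a primary alcohol under essentially neutral conditions.

Step 12
Reactants: 22 methyl (4E)-7-iodo-4-methylhept-4-enoate; 23 ethyl (triphenylphosphoranylidene)acetate
Product: 25 1-ethyl 9-methyl (5E)-6-methyl-2-(triphenylphosphoranylidene)non-5-enedioate, via phosphonium iodide 24 (not isolated)
Conditions: MeCN, reflux; then cold dilute aq. NaOH/CH2Cl2, short contact
Reagents that add atoms: none
Why: C-Alkylation of a stabilised phosphorane by a primary iodide forms C8–C9, brief cold base converts the salt into the α-substituted ylide, and the weakly basic ylide should not eliminate the homoallylic iodide.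

Step 13
Reactants: 14 (4Z,7E)-9-hydroxy-4-methyl-8-(4-methylpent-3-en-1-yl)nona-4,7-dienal; 25 1-ethyl 9-methyl (5E)-6-methyl-2-(triphenylphosphoranylidene)non-5-enedioate
Product: 26 methyl (4E,8E,12Z,15E)-8-(ethoxycarbonyl)-17-hydroxy-4,12-dimethyl-16-(4-methylpent-3-en-1-yl)heptadeca-4,8,12,15-tetraenoate
Conditions: toluene, 90 °C
Reagents that add atoms: none
Why: Wittig olefination with an α-substituted ester-stabilised ylide and an unhindered aldehyde should give the E (tiglate-type) enoate with C6 trans to the ester, and it tolerates the free hydroxyl group.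

Step 14
Reactants: 26 methyl (4E,8E,12Z,15E)-8-(ethoxycarbonyl)-17-hydroxy-4,12-dimethyl-16-(4-methylpent-3-en-1-yl)heptadeca-4,8,12,15-tetraenoate
Product: 27 (4E,8E,12Z,15E)-8-(ethoxycarbonyl)-17-hydroxy-4,12-dimethyl-16-(4-methylpent-3-en-1-yl)heptadeca-4,8,12,15-tetraenoic acid
Conditions: LiOH (1.2 equiv), THF/H2O, 0 °C to rt; then aq. HCl to pH 3
Reagents that add atoms: lithium hydroxide [Li+].[OH-]
Why: Chemoselective saponification, because the unhindered saturated methyl ester is attacked far faster than the conjugated, α-branched ethyl ester.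

Step 15
Reactants: 27 (4E,8E,12Z,15E)-8-(ethoxycarbonyl)-17-hydroxy-4,12-dimethyl-16-(4-methylpent-3-en-1-yl)heptadeca-4,8,12,15-tetraenoic acid
Product: 28 ethyl (5E,9E,13Z,16E)-5,13-dimethyl-17-(4-methylpent-3-en-1-yl)-2-oxo-1-oxacyclooctadeca-5,9,13,16-tetraene-9-carboxylate
Conditions: 2-methyl-6-nitrobenzoic anhydride (MNBA), DMAP, CH2Cl2 (about 1 mM), slow addition, rt
Reagents that add atoms: none
Why: Shiina macrolactonisation (mixed anhydride, nucleophilic catalysis, slow addition) of an unhindered primary allylic alcohol, in which four rigid alkenes lower the entropic cost of closing the temporary 18-membered ring.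

Step 16
Reactants: 28 ethyl (5E,9E,13Z,16E)-5,13-dimethyl-17-(4-methylpent-3-en-1-yl)-2-oxo-1-oxacyclooctadeca-5,9,13,16-tetraene-9-carboxylate
Product: 31 (1S,3E,7E,11Z,14S)-7-(ethoxycarbonyl)-3,11-dimethyl-14-(6-methylhepta-1,5-dien-2-yl)cyclotetradeca-3,7,11-triene-1-carboxylic acid, via boron ketene acetal 29 (not isolated), via acyloxyborane 30 (not isolated)
Conditions: (4S,5S)-2-bromo-1,3-bis{[3,5-bis(trifluoromethyl)phenyl]sulfonyl}-4,5-diphenyl-1,3,2-diazaborolidine (1.3 equiv, made from the (S,S)-bis-sulfonamide and BBr3 in CH2Cl2, volatiles removed), iPr2NEt, CH2Cl2, −78 °C; then −20 to 4 °C; aqueous work-up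
Reagents that add atoms: (S,S)-diazaborolidine bromide BrB1N(S(=O)(=O)c2cc(C(F)(F)F)cc(C(F)(F)F)c2)[C@@H](c2ccccc2)[C@@H](N1S(=O)(=O)c1cc(C(F)(F)F)cc(C(F)(F)F)c1)c1ccccc1 (its atoms stay only in 29 and 30)
Why: The B–Br Lewis acid binds the lactone carbonyl and iPr2NEt removes a C14–H, the only α-proton in the molecule, to give the Z(O) boron ketene acetal 29 (C13 cis to O–B), in which C14=C(OB)–O–C16H2–C15=C1 is an allyl vinyl ether. On warming, this array undergoes a suprafacial [3,3]-sigmatropic shift (boron-enolate Ireland–Claisen rearrangement, whose closest known type is the reagent-controlled ring contraction of macrocyclic allylic lactones of terpenoid origin) that makes C1–C14, breaks O–C16 and moves the π bond to C15=C16H2. The 14-membered carbocycle is thus closed transannularly through a six-membered chair transition state inside the 18-membered ring (four-atom ring contraction), so the carbon–carbon closure is unimolecular and needs no high dilution. C14 is set by the enolate face that the C2-symmetric bis-sulfonamide ligand on boron leaves open, and C1 follows from it through the chair, in which the E C1=C15 geometry and the Z(O) enolate geometry place both ring arms (C2 and C13) equatorial and give the syn (1S,14S) acid; C1 is S here only because C14 now outranks C2, and its spatial arrangement is that of R in the target. The step needs chemoselective enolisation (secured because the C8 enoate has no α-hydrogen and its vinylogous C6–H is kinetically much less acidic), periselectivity (only one oxygen-bearing 1,5-diene array exists) and chair over boat (favoured by the E alkene and the long unstrained twelve-atom bridge C2–C13). A minor anti diastereomer, which would carry the wrong C1, could be separated at this stage before C14 is erased.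

Step 17
Reactants: 31 (1S,3E,7E,11Z,14S)-7-(ethoxycarbonyl)-3,11-dimethyl-14-(6-methylhepta-1,5-dien-2-yl)cyclotetradeca-3,7,11-triene-1-carboxylic acid
Product: 33 ethyl (1E,5Z,8R,11E)-5,11-dimethyl-8-(6-methylhepta-1,5-dien-2-yl)cyclotetradeca-1,5,11-triene-1-carboxylate, via thiohydroxamate ester 32 (not isolated)
Conditions: DCC, 1-hydroxypyridine-2(1H)-thione, DMAP (cat.), CH2Cl2, 0 °C to rt, dark; filter, concentrate; Bu3SnH (0.5 M), toluene, tungsten lamp, 0 °C to rt
Reagents that add atoms: 1-hydroxypyridine-2(1H)-thione ON1C=CC=CC1=S (its atoms stay only in 32)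
Why: Barton reductive decarboxylation, in which loss of CO2 from the acyloxy radical gives the secondary C14 radical and hydrogen transfer from concentrated Bu3SnH should outrun 3-exo and 6-exo attack on the neighbouring alkenes; C1 is untouched, and a tin hydride is preferred to a thiol because thiyl radicals abstract the bis-allylic C2–H.

Step 18
Reactants: 33 ethyl (1E,5Z,8R,11E)-5,11-dimethyl-8-(6-methylhepta-1,5-dien-2-yl)cyclotetradeca-1,5,11-triene-1-carboxylate
Product: 34 (1E,5Z,8R,11E)-5,11-dimethyl-8-(6-methylhepta-1,5-dien-2-yl)cyclotetradeca-1,5,11-triene-1-carboxylic acid (target)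
Conditions: LiOH (excess), THF/EtOH/H2O, 60 °C; then aq. HCl
Reagents that add atoms: lithium hydroxide [Li+].[OH-]
Why: Saponification of the hindered conjugated ester under forcing conditions, which cannot epimerise C1 because that carbon carries no acidifying group.

Compound list
1 | neryl acetate | CC(=O)OC/C=C(/C)CCC=C(C)C | starting material
2 | (2Z)-5-(3,3-dimethyloxiran-2-yl)-3-methylpent-2-en-1-yl acetate (racemic) | CC(=O)OC/C=C(/C)CCC1OC1(C)C | intermediate
3 | (2Z)-3-methyl-6-oxohex-2-en-1-yl acetate | CC(=O)OC/C=C(/C)CCC=O | intermediate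
4 | (2Z)-6,6-dimethoxy-3-methylhex-2-en-1-yl acetate (not isolated) | CC(=O)OC/C=C(/C)CCC(OC)OC | intermediate
5 | (2Z)-6,6-dimethoxy-3-methylhex-2-en-1-ol | OC/C=C(/C)CCC(OC)OC | intermediate
6 | (2Z)-6,6-dimethoxy-3-methylhex-2-en-1-yl methanesulfonate (not isolated) | CS(=O)(=O)OC/C=C(/C)CCC(OC)OC | intermediate
7 | (2Z)-1-bromo-6,6-dimethoxy-3-methylhex-2-ene | BrC/C=C(/C)CCC(OC)OC | intermediate
8 | propargyl alcohol | C#CCO | starting material
9 | (5Z)-9,9-dimethoxy-6-methylnon-5-en-2-yn-1-ol | OCC#CC/C=C(/C)CCC(OC)OC | intermediate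
10 | 5-bromo-2-methylpent-2-ene | CC(C)=CCCBr | starting material
11 | (4-methylpent-3-en-1-yl)magnesium bromide (not isolated) | CC(C)=CCC[Mg]Br | intermediate
12 | five-membered oxamagnesacycle, Mg on C1 and on the C16 oxygen (not isolated) | COC(OC)CC/C(C)=C\CC1=C(CCC=C(C)C)CO[Mg]1 | intermediate
13 | (2E,5Z)-9,9-dimethoxy-6-methyl-2-(4-methylpent-3-en-1-yl)nona-2,5-dien-1-ol | OC/C(CCC=C(C)C)=C/C/C=C(/C)CCC(OC)OC | intermediate
14 | (4Z,7E)-9-hydroxy-4-methyl-8-(4-methylpent-3-en-1-yl)nona-4,7-dienal | OC/C(CCC=C(C)C)=C/C/C=C(/C)CCC=O | intermediate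
15 | 3-[(tert-butyldimethylsilyl)oxy]propanal | O=CCCO[Si](C)(C)C(C)(C)C | starting material
16 | isopropenylmagnesium bromide | C=C(C)[Mg]Br | starting material
17 | 5-[(tert-butyldimethylsilyl)oxy]-2-methylpent-1-en-3-ol (racemic) | C=C(C)C(O)CCO[Si](C)(C)C(C)(C)C | intermediate
18 | trimethyl orthoacetate | CC(OC)(OC)OC | starting material
19 | 1-methoxyvinyl ether of 17, mixed ketene acetal (not isolated) | C=C(OC)OC(CCO[Si](C)(C)C(C)(C)C)C(C)=C | intermediate
20 | methyl (4E)-7-[(tert-butyldimethylsilyl)oxy]-4-methylhept-4-enoate | COC(=O)CC/C(C)=C/CCO[Si](C)(C)C(C)(C)C | intermediate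
21 | methyl (4E)-7-hydroxy-4-methylhept-4-enoate | COC(=O)CC/C(C)=C/CCO | intermediate
22 | methyl (4E)-7-iodo-4-methylhept-4-enoate | COC(=O)CC/C(C)=C/CCI | intermediate
23 | ethyl (triphenylphosphoranylidene)acetate | CCOC(=O)C=P(c1ccccc1)(c1ccccc1)c1ccccc1 | starting material
24 | [(5E)-1-ethoxy-9-methoxy-6-methyl-1,9-dioxonon-5-en-2-yl]triphenylphosphonium iodide (not isolated) | CCOC(=O)C(CC/C=C(\C)CCC(=O)OC)[P+](c1ccccc1)(c1ccccc1)c1ccccc1.[I-] | intermediate
25 | 1-ethyl 9-methyl (5E)-6-methyl-2-(triphenylphosphoranylidene)non-5-enedioate | CCOC(=O)C(CC/C=C(\C)CCC(=O)OC)=P(c1ccccc1)(c1ccccc1)c1ccccc1 | intermediate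
26 | methyl (4E,8E,12Z,15E)-8-(ethoxycarbonyl)-17-hydroxy-4,12-dimethyl-16-(4-methylpent-3-en-1-yl)heptadeca-4,8,12,15-tetraenoate | OC/C(CCC=C(C)C)=C/C/C=C(/C)CC/C=C(/C(=O)OCC)CC/C=C(\C)CCC(=O)OC | intermediate
27 | (4E,8E,12Z,15E)-8-(ethoxycarbonyl)-17-hydroxy-4,12-dimethyl-16-(4-methylpent-3-en-1-yl)heptadeca-4,8,12,15-tetraenoic acid | OC/C(CCC=C(C)C)=C/C/C=C(/C)CC/C=C(/C(=O)OCC)CC/C=C(\C)CCC(=O)O | intermediate
28 | ethyl (5E,9E,13Z,16E)-5,13-dimethyl-17-(4-methylpent-3-en-1-yl)-2-oxo-1-oxacyclooctadeca-5,9,13,16-tetraene-9-carboxylate (18-membered lactone) | O1C/C(CCC=C(C)C)=C/C/C=C(/C)CC/C=C(/C(=O)OCC)CC/C=C(\C)CCC1=O | intermediate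
29 | Z(O) boron ketene acetal of 28 carrying the (S,S)-diazaborolidine, C13 cis to O–B (not isolated) | O1C/C(CCC=C(C)C)=C/C/C=C(/C)CC/C=C(/C(=O)OCC)CC/C=C(\C)C/C=C1\OB2N(S(=O)(=O)c3cc(C(F)(F)F)cc(C(F)(F)F)c3)[C@@H](c3ccccc3)[C@@H](N2S(=O)(=O)c2cc(C(F)(F)F)cc(C(F)(F)F)c2)c2ccccc2 | intermediate
30 | acyloxyborane of 31 carrying the (S,S)-diazaborolidine (not isolated) | C=C(CCC=C(C)C)[C@H]1C/C=C(/C)CC/C=C(/C(=O)OCC)CC/C=C(\C)C[C@@H]1C(=O)OB2N(S(=O)(=O)c3cc(C(F)(F)F)cc(C(F)(F)F)c3)[C@@H](c3ccccc3)[C@@H](N2S(=O)(=O)c2cc(C(F)(F)F)cc(C(F)(F)F)c2)c2ccccc2 | intermediate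
31 | (1S,3E,7E,11Z,14S)-7-(ethoxycarbonyl)-3,11-dimethyl-14-(6-methylhepta-1,5-dien-2-yl)cyclotetradeca-3,7,11-triene-1-carboxylic acid | C=C(CCC=C(C)C)[C@H]1C/C=C(/C)CC/C=C(/C(=O)OCC)CC/C=C(\C)C[C@@H]1C(=O)O | intermediate
32 | 2-thioxopyridin-1(2H)-yl ester of 31 (not isolated) | C=C(CCC=C(C)C)[C@H]1C/C=C(/C)CC/C=C(/C(=O)OCC)CC/C=C(\C)C[C@@H]1C(=O)ON2C=CC=CC2=S | intermediate
33 | ethyl (1E,5Z,8R,11E)-5,11-dimethyl-8-(6-methylhepta-1,5-dien-2-yl)cyclotetradeca-1,5,11-triene-1-carboxylate | C=C(CCC=C(C)C)[C@H]1C/C=C(/C)CC/C=C(/C(=O)OCC)CC/C=C(\C)CC1 | intermediate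
34 | (1E,5Z,8R,11E)-5,11-dimethyl-8-(6-methylhepta-1,5-dien-2-yl)cyclotetradeca-1,5,11-triene-1-carboxylic acid | C=C(CCC=C(C)C)[C@H]1C/C=C(/C)CC/C=C(/C(=O)O)CC/C=C(\C)CC1 | target

Total step count: 18.
Longest linear sequence: 13 steps (steps 1–7 and 13–18).

Steps most likely to fail

**Step 16.** The bulky Lewis acid may be tied up by the C8 ester or may start vinylogous deprotonation at C6. Chair/boat leakage or weak facial discrimination in the flexible 18-membered ring would also lower the enantiomeric purity at C1. The fallback changes the source of chirality from reagent control to resolution, and the enolisation from soft boron to kinetic lithium/silicon.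
- From 28, LiN(iPr)2 in the presence of Me3SiCl (THF/DMPU, −78 °C) would give the trimethylsilyl ketene acetal F1, which should undergo the same ring contraction on warming to room temperature.
- Mild acidic work-up would give the racemic syn acid F2.
- Crystallisation with 1-phenylethylamine (one enantiomer, chosen to precipitate the (1S,14S) acid) would give the less soluble diastereomeric ammonium salt F3, and acidification comes back to the route at 31.

**Step 6.** Addition of a primary alkyl Grignard reagent to an internal alkynol may be slow. That would allow base-induced migration of the skipped enyne into conjugation at C2, or regiochemical leakage. The fallback replaces carbometalation by hydrometalation and cross-coupling.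
- From 9, hydroxyl-directed trans-hydrostannation (Bu3SnH, [Cp*RuCl]4 cat., CH2Cl2) would give the proximal alkenylstannane F4.
- I2 in CH2Cl2 at 0 °C would give the alkenyl iodide F5 with retention.
- Negishi coupling of F5 with the alkylzinc bromide F6 (made from 11 and ZnBr2) under Pd(dppf)Cl2 in THF comes back to the route at 13 with the same E geometry.

**Step 17.** The C14 radical may rearrange by 1,2-vinyl migration through a cyclopropylcarbinyl radical, or cyclise onto the side-chain alkene, before hydrogen transfer. Chain-carrying radicals may also isomerise the Z alkene. The fallback removes the helper carbon without free radicals.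
- From 31, isobutyl chloroformate and N-methylmorpholine would give the mixed anhydride F7.
- NaBH4 would reduce F7 to the primary alcohol F8, and Dess–Martin periodinane would give the aldehyde F9.
- Tsuji–Wilkinson decarbonylation of F9 with stoichiometric RhCl(PPh3)3 in hot toluene comes back to the route at 33.

Further compounds
F1 | step 16 | trimethylsilyl ketene acetal of lactone 28 (C13 cis to O–Si) | O1C/C(CCC=C(C)C)=C/C/C=C(/C)CC/C=C(/C(=O)OCC)CC/C=C(\C)C/C=C1\O[Si](C)(C)C
F2 | step 16 | racemic syn acid (31 together with its mirror image) | C=C(CCC=C(C)C)[C@H]1C/C=C(/C)CC/C=C(/C(=O)OCC)CC/C=C(\C)C[C@@H]1C(=O)O.C=C(CCC=C(C)C)[C@@H]1C/C=C(/C)CC/C=C(/C(=O)OCC)CC/C=C(\C)C[C@H]1C(=O)O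
F3 | step 16 | 1-phenylethylammonium salt of 31 (configuration of the amine not encoded in the SMILES) | C=C(CCC=C(C)C)[C@H]1C/C=C(/C)CC/C=C(/C(=O)OCC)CC/C=C(\C)C[C@@H]1C(=O)[O-].CC([NH3+])c1ccccc1
F4 | step 6 | (2Z,5Z)-9,9-dimethoxy-6-methyl-2-(tributylstannyl)nona-2,5-dien-1-ol | OC/C([Sn](CCCC)(CCCC)CCCC)=C/C/C=C(/C)CCC(OC)OC
F5 | step 6 | (2Z,5Z)-2-iodo-9,9-dimethoxy-6-methylnona-2,5-dien-1-ol | OC/C(I)=C/C/C=C(/C)CCC(OC)OC
F6 | step 6 | (4-methylpent-3-en-1-yl)zinc bromide | CC(C)=CCC[Zn]Br
F7 | step 17 | isobutyl carbonic mixed anhydride of 31 | C=C(CCC=C(C)C)[C@H]1C/C=C(/C)CC/C=C(/C(=O)OCC)CC/C=C(\C)C[C@@H]1C(=O)OC(=O)OCC(C)C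
F8 | step 17 | C14 hydroxymethyl compound (CH2OH in place of CO2H of 31, same configuration) | C=C(CCC=C(C)C)[C@H]1C/C=C(/C)CC/C=C(/C(=O)OCC)CC/C=C(\C)C[C@@H]1CO
F9 | step 17 | C14 carbaldehyde (CHO in place of CO2H of 31, same configuration) | C=C(CCC=C(C)C)[C@H]1C/C=C(/C)CC/C=C(/C(=O)OCC)CC/C=C(\C)C[C@@H]1C=O
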